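**Retrosynthetic overview**
- The C1 acid comes from a C1 primary alcohol by a neutral oxidation in the last step.
- The C6–C7 bond is cut to give an acyl thioester (C1–C6, fragment 1) and an alkylzinc bromide (C7–C22, fragment 2). Coupling, closure of the 1,2-dioxane and ketalisation at C6 run in one flask.
- Enabling feature: in ring A (O1–O2–C3–C4–C5–C6), C6 is a ketone carbon masked as a methyl perketal, 1,4 to the peroxy carbon C3. In the (3S,6R) isomer C6–OMe is axial (anomeric to O1) and the carbon chains at C3 and C6 are equatorial, so ring A with this C6 configuration is the thermodynamic sink of C3–OOH + C6=O + MeOH.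
- Fragment 1 comes from pent-4-enoyl chloride, crotonaldehyde and an acetone-derived hydroperoxide. The sequence is cross-metathesis, amine-catalysed asymmetric conjugate peroxidation (sets C3), then a temporary 1,2,4-trioxepane (ring T) that masks C3–OOH and C1–OH together.
- Fragment 2 comes from dec-9-en-1-ol and pent-4-yn-1-ol by Wacker, Takai, Sonogashira, Appel and zinc insertion. Ring order: T first (step 5), A second (step 12, while T is taken apart).

Key step: step 12

Remark: locants follow the C22 chain of the target (C1 = carboxyl carbon, C3 and C6 = ring carbons, C21 = side-chain ketone). The sense of induction in step 4 is assumed from the usual shielding model of diarylprolinol silyl ether iminium ions.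

**Step 1**
Reactants: 1 pent-4-enoyl chloride
Product: 2 S-ethyl pent-4-enethioate
Conditions: EtSH (1.1 equiv), Et3N (1.2 equiv), CH2Cl2, 0 °C to 23 °C
Reagents that add atoms: ethanethiol, CCS
Why: S-Acylation of a thiol by an acid chloride (Schotten–Baumann type) is fast and clean and installs from the start the thioester that later acts as the acyl donor at C6.

**Step 2**
Reactants: 2 S-ethyl pent-4-enethioate; 3 (E)-but-2-enal (crotonaldehyde)
Product: 4 S-ethyl (4E)-6-oxohex-4-enethioate
Conditions: 3 (4 equiv), second-generation Hoveyda–Grubbs catalyst RuCl2(H2IMes)(=CH-C6H4-2-OiPr) (2 mol %), CH2Cl2, 40 °C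
Reagents that add atoms: none
Why: Olefin cross-metathesis between a terminal alkene and an excess of an electron-poor enal partner should give the E-enal under thermodynamic control, and S-alkyl thioesters are tolerated by this chelated ruthenium carbene.

**Step 3**
Reactants: 5 2,3-dimethylbut-2-ene
Product: 6 2-methoxypropan-2-yl hydroperoxide
Conditions: O3/O2, MeOH/CH2Cl2, −78 °C; N2 purge; kept and dosed as a toluene solution
Reagents that add atoms: ozone, [O-][O+]=O; methanol, CO
Why: Ozonolysis by the Criegee mechanism splits the alkene into acetone and acetone O-oxide, and methanol traps the carbonyl oxide as the α-methoxy hydroperoxide, a hydrogen peroxide equivalent masked at one end by an acid-labile ketal.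

**Step 4**
Reactants: 4 S-ethyl (4E)-6-oxohex-4-enethioate; 6 2-methoxypropan-2-yl hydroperoxide
Product: 8 S-ethyl (4S)-6-hydroxy-4-[(2-methoxypropan-2-yl)peroxy]hexanethioate, via peroxy aldehyde 7 (not isolated)
Conditions: 6 (1.5 equiv), (R)-2-[diphenyl(trimethylsilyloxy)methyl]pyrrolidine (20 mol %), 4-nitrobenzoic acid (20 mol %), toluene, 0 °C; then MeOH, NaBH4, −30 °C
Reagents that add atoms: none
Why: Iminium-catalysed enantioselective conjugate peroxidation (oxa-Michael addition) of an enal, in which the CPh2(OSiMe3) arm of the (R)-amine shields the Re face of C3 of the s-trans E-iminium ion so that the hydroperoxide should add to the Si face and set (S)-C3, the acid co-catalyst protonates the enamine before it can close to an epoxide, and the cold borohydride reduction in the same flask removes the aldehyde before retro-addition can erode C3 while dialkyl peroxide and thioester survive.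

**Step 5**
Reactants: 8 S-ethyl (4S)-6-hydroxy-4-[(2-methoxypropan-2-yl)peroxy]hexanethioate
Product: 9 S-ethyl 3-[(7S)-3,3-dimethyl-1,2,4-trioxepan-7-yl]propanethioate
Conditions: camphorsulfonic acid (5 mol %), 5 Å molecular sieves, CH2Cl2 (0.02 M), 23 °C; Et3N quench
Reagents that add atoms: none
Why: Acid-catalysed intramolecular transketalisation, the known way from 3-peroxy alcohols to 1,2,4-trioxepanes, lets the C1 hydroxyl displace methanol at the acetone ketal carbon (uptake of methanol by the sieves drives the closure), so that one temporary ring T masks both O–H functions, and C3 is untouched because no bond to it breaks.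

**Step 6**
Reactants: 10 dec-9-en-1-ol
Product: 11 10-hydroxydecan-2-one
Conditions: PdCl2 (10 mol %), CuCl (1 equiv), O2 (1 atm), DMF/H2O (7:1), 23 °C
Reagents that add atoms: water, O
Why: Tsuji–Wacker oxidation proceeds by Markovnikov hydroxypalladation of the terminal alkene and β-hydride elimination to the methyl ketone, and the remote primary alcohol is inert.

**Step 7**
Reactants: 11 10-hydroxydecan-2-one
Product: 12 9-oxodecanal
Conditions: TEMPO (10 mol %), PhI(OAc)2 (1.1 equiv), CH2Cl2, 23 °C
Reagents that add atoms: none
Why: Oxoammonium (TEMPO) oxidation of a primary alcohol stops at the aldehyde in an anhydrous medium and does not touch the ketone.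

**Step 8**
Reactants: 12 9-oxodecanal
Product: 13 (10E)-11-iodoundec-10-en-2-one
Conditions: CrCl2 (6 equiv), CHI3 (2 equiv), 1,4-dioxane/THF (6:1), 0 °C to 23 °C
Reagents that add atoms: iodoform, IC(I)I
Why: Takai olefination, in which the geminal dichromium species from CHI3 and CrCl2 adds to the aldehyde far faster than to the methyl ketone and the anti elimination should favour the E-vinyl iodide, a preference raised by the dioxane-rich solvent, with any Z isomer removed by chromatography here or after step 9.

**Step 9**
Reactants: 13 (10E)-11-iodoundec-10-en-2-one; 14 pent-4-yn-1-ol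
Product: 15 (10E)-16-hydroxyhexadec-10-en-12-yn-2-one
Conditions: 14 (1.3 equiv), PdCl2(PPh3)2 (3 mol %), CuI (6 mol %), Et3N (3 equiv), THF, 23 °C, degassed
Reagents that add atoms: none
Why: Sonogashira coupling of a vinyl iodide with a terminal alkyne runs at room temperature with retention of the alkene geometry and tolerates the free alcohol and the ketone.

**Step 10**
Reactants: 15 (10E)-16-hydroxyhexadec-10-en-12-yn-2-one
Product: 16 (10E)-16-bromohexadec-10-en-12-yn-2-one
Conditions: CBr4 (1.2 equiv), PPh3 (1.25 equiv), CH2Cl2, 0 °C
Reagents that add atoms: tetrabromomethane, BrC(Br)(Br)Br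
Why: Appel reaction, an SN2 displacement of the alkoxyphosphonium ion by bromide under neutral conditions, leaves ketone and enyne alone, and bromide is chosen over iodide because no iodide may be carried into the acidic stage of step 12.

**Step 11**
Reactants: 16 (10E)-16-bromohexadec-10-en-12-yn-2-one
Product: 17 [(6E)-15-oxohexadec-6-en-4-yn-1-yl]zinc bromide, kept as a titrated THF solution with LiCl
Conditions: Zn dust (2 equiv, activated with BrCH2CH2Br 5 mol % and Me3SiCl 2 mol %), LiCl (1.5 equiv), THF, 50 °C; solution decanted from excess Zn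
Reagents that add atoms: zinc, [Zn]
Why: Direct insertion of LiCl-activated zinc into the primary C–Br bond gives an alkylzinc halide that does not add to ketones, and the transient 4-pentynyl-type radical has no favourable cyclisation mode (4-exo or 5-endo), so the enyne stays intact.

**Step 12**
Reactants: 9 S-ethyl 3-[(7S)-3,3-dimethyl-1,2,4-trioxepan-7-yl]propanethioate; 17 [(6E)-15-oxohexadec-6-en-4-yn-1-yl]zinc bromide
Product: 21 2-[(3S,6R)-6-methoxy-6-[(6E)-15-oxohexadec-6-en-4-yn-1-yl]-1,2-dioxan-3-yl]ethan-1-ol, via keto trioxepane 18 (not isolated), via hydroperoxy ketone 19 (not isolated), via dioxanol 20 (not isolated)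
Conditions: 17 (1.3 equiv), PdCl2(PPh3)2 (3 mol %), toluene/THF, 23 °C, degassed; then MeOH, N-ethylmaleimide (1.5 equiv), 0 °C; then TsOH·H2O (1.5 equiv, about 0.2 equiv stays free once the basic zinc salts are neutralised), MeOH (0.03 M), 23 °C until the C6 epimers have equilibrated; H2O (5 vol %), 10 min; NaHCO3
Reagents that add atoms: methanol, CO
Why: Fukuyama coupling: zerovalent palladium inserts into the C(acyl)–S bond of 9, the primary alkyl group passes from zinc to palladium and reductive elimination forges the C6–C7 bond of ketone 18 at room temperature, a reaction type that should leave ketones, enynes and dialkyl peroxides alone. N-Ethylmaleimide then caps the ethanethiolate and the free phosphine by conjugate addition, and acidic methanol opens ring T (acid methanolysis of a perketal), after which the freed C3 hydroperoxide of 19 adds to the new C6 carbonyl in a 6-exo-trig closure of ring A and dioxanol 20 ionises to a peroxycarbenium ion that takes up methanol. C3 keeps its configuration because no bond to it is broken, while C6 is set under thermodynamic control relayed from C3: ketal exchange is reversible, so both C6 epimers should drain into the chair with the C3 and C6 carbon chains equatorial and the methoxy group axial (overlap of an O1 lone pair with the σ* orbital of C6–OMe), which is the (3S,6R) isomer, and axial attack of methanol on the cation leads the same way. The chemoselectivity that is needed lies in the substrate: only the thioester undergoes oxidative addition, so the C21 ketone is a spectator, and only the C6 carbonyl lies 1,4 to the hydroperoxide, so it alone is locked as a cyclic perketal, whereas any dimethyl ketal at C21 reverts in the short aqueous hold. The zinc reagent is a bromide because iodide would reduce the transient hydroperoxide in acid, and the large excess of methanol keeps the C1 hydroxyl from closing a strained bicyclo[3.2.2] ketal onto C6. The closest known reaction types are the thioester–organozinc ketone synthesis, palladium-catalysed couplings run on peroxide-bearing substrates and the closure of 4-hydroperoxy ketones to 3-alkoxy-1,2-dioxanes in acidic alcohols.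

**Step 13**
Reactants: 21 2-[(3S,6R)-6-methoxy-6-[(6E)-15-oxohexadec-6-en-4-yn-1-yl]-1,2-dioxan-3-yl]ethan-1-ol
Product: 23 2-[(3S,6R)-6-methoxy-6-[(6E)-15-oxohexadec-6-en-4-yn-1-yl]-1,2-dioxan-3-yl]acetic acid, via dioxanyl acetaldehyde 22 (not isolated)
Conditions: TEMPO (20 mol %), PhI(OAc)2 (2.3 equiv), MeCN/phosphate buffer pH 7 (1:1), 0 °C to 23 °C; extraction at pH 4 to 5
Reagents that add atoms: water, O
Why: Oxoammonium (TEMPO) oxidation with PhI(OAc)2 as terminal oxidant takes the primary alcohol to aldehyde 22 and, through its hydrate, to the acid at buffered neutral pH, so that neither base (β-elimination of the C3 peroxide) nor strong acid (ionisation at C6) can touch the two stereocentres, and ketone, enyne and O–O bond are inert to this oxidant.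

**Compound list**
1 | pent-4-enoyl chloride | C=CCCC(=O)Cl | starting material
2 | S-ethyl pent-4-enethioate | C=CCCC(=O)SCC | intermediate
3 | (E)-but-2-enal | C/C=C/C=O | starting material
4 | S-ethyl (4E)-6-oxohex-4-enethioate | CCSC(=O)CC/C=C/C=O | intermediate
5 | 2,3-dimethylbut-2-ene | CC(C)=C(C)C | starting material
6 | 2-methoxypropan-2-yl hydroperoxide | COC(C)(C)OO | intermediate
7 | S-ethyl (4S)-4-[(2-methoxypropan-2-yl)peroxy]-6-oxohexanethioate | CCSC(=O)CC[C@@H](CC=O)OOC(C)(C)OC | intermediate
8 | S-ethyl (4S)-6-hydroxy-4-[(2-methoxypropan-2-yl)peroxy]hexanethioate | CCSC(=O)CC[C@@H](CCO)OOC(C)(C)OC | intermediate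
9 | S-ethyl 3-[(7S)-3,3-dimethyl-1,2,4-trioxepan-7-yl]propanethioate | CCSC(=O)CC[C@@H](CCO1)OOC1(C)C | intermediate
10 | dec-9-en-1-ol | C=CCCCCCCCCO | starting material
11 | 10-hydroxydecan-2-one | CC(=O)CCCCCCCCO | intermediate
12 | 9-oxodecanal | CC(=O)CCCCCCCC=O | intermediate
13 | (10E)-11-iodoundec-10-en-2-one | CC(=O)CCCCCCC/C=C/I | intermediate
14 | pent-4-yn-1-ol | C#CCCCO | starting material
15 | (10E)-16-hydroxyhexadec-10-en-12-yn-2-one | CC(=O)CCCCCCC/C=C/C#CCCCO | intermediate
16 | (10E)-16-bromohexadec-10-en-12-yn-2-one | CC(=O)CCCCCCC/C=C/C#CCCCBr | intermediate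
17 | [(6E)-15-oxohexadec-6-en-4-yn-1-yl]zinc bromide | CC(=O)CCCCCCC/C=C/C#CCCC[Zn]Br | intermediate
18 | (10E)-19-[(7S)-3,3-dimethyl-1,2,4-trioxepan-7-yl]nonadec-10-en-12-yne-2,17-dione | CC(=O)CCCCCCC/C=C/C#CCCCC(=O)CC[C@@H](CCO1)OOC1(C)C | intermediate
19 | (10E,20S)-20-hydroperoxy-22-hydroxydocos-10-en-12-yne-2,17-dione | CC(=O)CCCCCCC/C=C/C#CCCCC(=O)CC[C@@H](CCO)OO | intermediate
20 | 2-[(3S)-6-hydroxy-6-[(6E)-15-oxohexadec-6-en-4-yn-1-yl]-1,2-dioxan-3-yl]ethan-1-ol (both C6 epimers) | CC(=O)CCCCCCC/C=C/C#CCCCC1(O)CC[C@@H](CCO)OO1 | intermediate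
21 | 2-[(3S,6R)-6-methoxy-6-[(6E)-15-oxohexadec-6-en-4-yn-1-yl]-1,2-dioxan-3-yl]ethan-1-ol | CO[C@@]1(CCCC#C/C=C/CCCCCCCC(C)=O)CC[C@@H](CCO)OO1 | intermediate
22 | 2-[(3S,6R)-6-methoxy-6-[(6E)-15-oxohexadec-6-en-4-yn-1-yl]-1,2-dioxan-3-yl]acetaldehyde | CO[C@@]1(CCCC#C/C=C/CCCCCCCC(C)=O)CC[C@@H](CC=O)OO1 | intermediate
23 | 2-[(3S,6R)-6-methoxy-6-[(6E)-15-oxohexadec-6-en-4-yn-1-yl]-1,2-dioxan-3-yl]acetic acid | CO[C@@]1(CCCC#C/C=C/CCCCCCCC(C)=O)CC[C@@H](CC(=O)O)OO1 | target

**Step count**
Total step count: 13. Longest linear sequence: 8 steps (steps 6 to 13, from dec-9-en-1-ol).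

**Steps most likely to fail**

**Step 12.**
- What may go wrong: cleavage of the O–O bond of ring T by zerovalent palladium, phosphine or the zinc reagent during the coupling. The transient hydroperoxide may also be reduced by residues of the coupling stage once the acid is added.
- Fallback: the C6–C7 bond is made before any peroxide is present. It sets out from 4 and 17.
- The same palladium-catalysed thioester–organozinc coupling, which tolerates aldehydes, followed by an ordinary aqueous work-up should give (2E,12E)-6,21-dioxodocosa-2,12-dien-10-ynal F1.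
- The amine-catalysed conjugate peroxidation of step 4 with 6 should then give (3S,12E)-3-[(2-methoxypropan-2-yl)peroxy]-6,21-dioxodocos-12-en-10-ynal F2.
- Aldehyde-selective reduction with NaBH(OAc)3 should give (10E,20S)-22-hydroxy-20-[(2-methoxypropan-2-yl)peroxy]docos-10-en-12-yne-2,17-dione F3.
- Metal-free TsOH in MeOH takes F3 through 19 and 20. The fallback comes back to the route at 21.

**Step 4.**
- What may go wrong: poor facial selectivity in the addition to the iminium ion, or erosion of the C3 configuration by reversible addition before the reduction.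
- Fallback: C3 is not controlled in the addition but sorted afterwards. It sets out from 4 and 6.
- The addition is run with the racemic form of the same amine and should give racemic S-ethyl 4-[(2-methoxypropan-2-yl)peroxy]-6-oxohexanethioate F4.
- F4 is reduced in the flask to racemic S-ethyl 6-hydroxy-4-[(2-methoxypropan-2-yl)peroxy]hexanethioate F5.
- F5 is closed as in step 5 to racemic S-ethyl 3-(3,3-dimethyl-1,2,4-trioxepan-7-yl)propanethioate F6.
- Preparative chromatography on a chiral stationary phase (amylose tris(3,5-dimethylphenylcarbamate), supercritical CO2/2-propanol) separates the wanted enantiomer from S-ethyl 3-[(7R)-3,3-dimethyl-1,2,4-trioxepan-7-yl]propanethioate F7. The fallback comes back to the route at 9.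

**Step 5.**
- What may go wrong: the seven-membered closure loses out to extrusion of the acetone unit as 2-methoxypropene and to intermolecular perketal exchange.
- Fallback: no temporary ring, but two independent acyclic masks. It sets out from 8.
- Et3SiCl and imidazole in CH2Cl2 should give S-ethyl (4S)-4-[(2-methoxypropan-2-yl)peroxy]-6-[(triethylsilyl)oxy]hexanethioate F8.
- Coupling of F8 with 17 under the conditions of step 12 should give in the flask (10E,20S)-20-[(2-methoxypropan-2-yl)peroxy]-22-[(triethylsilyl)oxy]docos-10-en-12-yne-2,17-dione F9.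
- The acidic methanol stage strips both masks from F9. The fallback comes back to the route at 19 and thus at 21.

**Further compounds**
F1 | step 12 | (2E,12E)-6,21-dioxodocosa-2,12-dien-10-ynal | CC(=O)CCCCCCC/C=C/C#CCCCC(=O)CC/C=C/C=O
F2 | step 12 | (3S,12E)-3-[(2-methoxypropan-2-yl)peroxy]-6,21-dioxodocos-12-en-10-ynal | CC(=O)CCCCCCC/C=C/C#CCCCC(=O)CC[C@@H](CC=O)OOC(C)(C)OC
F3 | step 12 | (10E,20S)-22-hydroxy-20-[(2-methoxypropan-2-yl)peroxy]docos-10-en-12-yne-2,17-dione | CC(=O)CCCCCCC/C=C/C#CCCCC(=O)CC[C@@H](CCO)OOC(C)(C)OC
F4 | step 4 | racemic S-ethyl 4-[(2-methoxypropan-2-yl)peroxy]-6-oxohexanethioate | CCSC(=O)CCC(CC=O)OOC(C)(C)OC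
F5 | step 4 | racemic S-ethyl 6-hydroxy-4-[(2-methoxypropan-2-yl)peroxy]hexanethioate | CCSC(=O)CCC(CCO)OOC(C)(C)OC
F6 | step 4 | racemic S-ethyl 3-(3,3-dimethyl-1,2,4-trioxepan-7-yl)propanethioate | CCSC(=O)CCC1CCOC(C)(C)OO1
F7 | step 4 | S-ethyl 3-[(7R)-3,3-dimethyl-1,2,4-trioxepan-7-yl]propanethioate | CCSC(=O)CC[C@H](CCO1)OOC1(C)C
F8 | step 5 | S-ethyl (4S)-4-[(2-methoxypropan-2-yl)peroxy]-6-[(triethylsilyl)oxy]hexanethioate | CCSC(=O)CC[C@@H](CCO[Si](CC)(CC)CC)OOC(C)(C)OC
F9 | step 5 | (10E,20S)-20-[(2-methoxypropan-2-yl)peroxy]-22-[(triethylsilyl)oxy]docos-10-en-12-yne-2,17-dione | CC(=O)CCCCCCC/C=C/C#CCCCC(=O)CC[C@@H](CCO[Si](CC)(CC)CC)OOC(C)(C)OC
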